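The flavanone is cut through ring C at C3–C4 and O1–C2. This exploits the ortho relationship on ring A between the carbonyl carbon C4 (on C4a) and O1 (on C8a), a latent salicylaldehyde, while C2–C3 with ring B is a latent arylacetylene. In one operation, rhodium-catalysed chelation-assisted hydroacylation of the alkyne joins the two fully elaborated halves at C3–C4, and a chiral amine–thiourea then closes O1–C2 by oxa-Michael addition, setting C2. The precursor is a 3-alkyl-2-hydroxy-4,6-bis(methoxymethoxy)benzaldehyde whose side-chain stereocentres come from trans-alkylation of (S)-β-methyl-γ-butyrolactone.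

Key step: step 10

Assumption: one of the two pseudoenantiomeric thioureas derived from quinine and quinidine is taken to induce the (2S) configuration in the ring closure; which one is to be established on the first run.

Step 1
Reactants: 1 (S)-4-methyldihydrofuran-2(3H)-one; 2 1-bromo-3-methylbut-2-ene (prenyl bromide)
Product: 4 (3S,4S)-4-methyl-3-(3-methylbut-2-en-1-yl)dihydrofuran-2(3H)-one, via lithium enolate 3 (not isolated)
Conditions: LDA, THF, −78 °C; then 2, −78 → −40 °C
Reagents that add atoms: none
Why: Kinetic lactone enolate alkylation with an allylic bromide should take place on the ring face anti to the C4 methyl group and so give the trans (3S,4S) lactone, the C4 centre being carried unchanged from the chiral pool.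

Step 2
Reactants: 5 phloroglucinol
Product: 6 1,3,5-tris(methoxymethoxy)benzene
Conditions: NaH, MOMCl, DMF, 0 °C → rt
Reagents that add atoms: chloromethyl methyl ether COCCl
Why: Williamson-type O-alkylation of the triphenoxide with the hard chloromethyl ether should give the tris(methoxymethyl) ether rather than C-alkylated material.

Step 3
Reactants: 6 1,3,5-tris(methoxymethoxy)benzene; 4 (3S,4S)-4-methyl-3-(3-methylbut-2-en-1-yl)dihydrofuran-2(3H)-one
Product: 8 (2S,3S)-4-hydroxy-3-methyl-2-(3-methylbut-2-en-1-yl)-1-[2,4,6-tris(methoxymethoxy)phenyl]butan-1-one, via aryllithium 7 (not isolated)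
Conditions: n-BuLi, THF, 0 °C; then 4, −78 → 0 °C; then H2O
Reagents that add atoms: none
Why: Directed ortho-lithiation between two methoxymethoxy groups gives a single aryllithium whose acyl substitution on the lactone should stop at the lithium lactolate, which opens to the γ-hydroxy ketone on work-up without touching either stereocentre.

Step 4
Reactants: 8 (2S,3S)-4-hydroxy-3-methyl-2-(3-methylbut-2-en-1-yl)-1-[2,4,6-tris(methoxymethoxy)phenyl]butan-1-one
Product: 9 (2S,3S)-4-[tert-butyl(dimethyl)silyl]oxy-3-methyl-2-(3-methylbut-2-en-1-yl)-1-[2,4,6-tris(methoxymethoxy)phenyl]butan-1-one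
Conditions: TBSCl, imidazole, DMF, 0 °C → rt
Reagents that add atoms: tert-butyldimethylsilyl chloride CC(C)(C)[Si](C)(C)Cl
Why: Imidazole-promoted silylation of the only hydroxyl group, a primary alcohol, should be fast and leaves the epimerisable ketone α-centre alone.

Step 5
Reactants: 9 (2S,3S)-4-[tert-butyl(dimethyl)silyl]oxy-3-methyl-2-(3-methylbut-2-en-1-yl)-1-[2,4,6-tris(methoxymethoxy)phenyl]butan-1-one
Product: 10 (2S,3S)-4-[tert-butyl(dimethyl)silyl]oxy-1-[2-hydroxy-4,6-bis(methoxymethoxy)phenyl]-3-methyl-2-(3-methylbut-2-en-1-yl)butan-1-one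
Conditions: MgBr2·OEt2, Et2O–CH2Cl2, 0 °C → rt; then H2O
Reagents that add atoms: none
Why: Chelation of the magnesium Lewis acid between the ketone oxygen and one flanking acetal oxygen should direct cleavage to a single ortho methoxymethyl ether (the two are equivalent by aryl rotation), the chelated magnesium phenoxide formed then resisting a second cleavage (chelation-directed acetal cleavage).

Step 6
Reactants: 10 (2S,3S)-4-[tert-butyl(dimethyl)silyl]oxy-1-[2-hydroxy-4,6-bis(methoxymethoxy)phenyl]-3-methyl-2-(3-methylbut-2-en-1-yl)butan-1-one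
Product: 13 2-[(2R)-2-[(2S)-1-[tert-butyl(dimethyl)silyl]oxypropan-2-yl]-5-methylhex-4-en-1-yl]-3,5-bis(methoxymethoxy)phenol, via aryl ethyl carbonate 11 (not isolated), via ortho-quinone methide 12 (not isolated)
Conditions: ClCO2Et, Et3N, THF, 0 °C; then NaBH4, THF–H2O, 0 °C → rt
Reagents that add atoms: none
Why: Borohydride reduction of the ortho-acylphenyl carbonate should proceed by ketone reduction, carbonate transfer and loss of ethyl carbonate to the ortho-quinone methide, whose conjugate reduction gives the benzylic methylene without involving the adjacent stereocentre (deoxygenation of an ortho-acylphenol through its ethyl carbonate).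

Step 7
Reactants: 13 2-[(2R)-2-[(2S)-1-[tert-butyl(dimethyl)silyl]oxypropan-2-yl]-5-methylhex-4-en-1-yl]-3,5-bis(methoxymethoxy)phenol
Product: 14 3-[(2R)-2-[(2S)-1-[tert-butyl(dimethyl)silyl]oxypropan-2-yl]-5-methylhex-4-en-1-yl]-2-hydroxy-4,6-bis(methoxymethoxy)benzaldehyde
Conditions: MgCl2, Et3N, (CH2O)n, THF, reflux
Reagents that add atoms: formaldehyde (as paraformaldehyde) C=O
Why: Magnesium phenoxide-directed ortho-formylation (Casnati–Skattebøl reaction) should deliver the formyl group only to the one free position ortho to the phenol, a second formaldehyde acting as hydride acceptor, while acetals and silyl ether are stable to the mildly basic medium.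

Step 8
Reactants: 15 2,4-dihydroxybenzaldehyde
Product: 16 2,4-bis(methoxymethoxy)benzaldehyde
Conditions: MOMCl, i-Pr2NEt, CH2Cl2, 0 °C → reflux
Reagents that add atoms: chloromethyl methyl ether COCCl
Why: O-Alkylation of both phenols with excess chloromethyl ether and amine base should go to completion on heating, the hydrogen-bonded ortho hydroxyl reacting last.

Step 9
Reactants: 16 2,4-bis(methoxymethoxy)benzaldehyde
Product: 17 1-ethynyl-2,4-bis(methoxymethoxy)benzene
Conditions: dimethyl (1-diazo-2-oxopropyl)phosphonate, K2CO3, MeOH, rt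
Reagents that add atoms: dimethyl (1-diazo-2-oxopropyl)phosphonate CC(=O)C(=[N+]=[N-])P(=O)(OC)OC
Why: Ohira–Bestmann (Seyferth–Gilbert) homologation should convert the non-enolisable aryl aldehyde into the terminal alkyne under mild base that the acetals tolerate.

Step 10
Reactants: 14 3-[(2R)-2-[(2S)-1-[tert-butyl(dimethyl)silyl]oxypropan-2-yl]-5-methylhex-4-en-1-yl]-2-hydroxy-4,6-bis(methoxymethoxy)benzaldehyde; 17 1-ethynyl-2,4-bis(methoxymethoxy)benzene
Product: 19 (2S)-2-[2,4-bis(methoxymethoxy)phenyl]-8-[(2R)-2-[(2S)-1-[tert-butyl(dimethyl)silyl]oxypropan-2-yl]-5-methylhex-4-en-1-yl]-5,7-bis(methoxymethoxy)-2,3-dihydro-4H-chromen-4-one, via (E)-2'-hydroxychalcone 18 (not isolated)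
Conditions: [Rh(cod)OMe]2 (cat.), 1,1'-bis(diphenylphosphino)ferrocene (dppf, cat.), toluene, 60 °C; then 1-[3,5-bis(trifluoromethyl)phenyl]-3-(9-deoxy-epi-quinin-9-yl or 9-deoxy-epi-quinidin-9-yl)thiourea (cat., the pseudoenantiomer that gives 19), 0 °C → rt
Reagents that add atoms: none
Why: The rhodium methoxide is converted by the free 2-OH of 14 into a monovalent rhodium aryloxide, which inserts into the adjacent aldehyde C–H bond to give a five-membered chelated acyl hydride of trivalent rhodium; syn hydrometallation of the terminal alkyne with rhodium on the unhindered terminal carbon and C–C reductive elimination then give the (E)-2'-hydroxychalcone 18 (C3–C4), after which the bifunctional thiourea binds the enone carbonyl while its quinuclidine nitrogen delivers the same phenol to the β-carbon (O1–C2). The closest known reaction types are the tandem rhodium-catalysed hydroacylation/oxa-Michael annulation of salicylaldehydes with alkynes to chroman-4-ones and the cinchona amine–thiourea-catalysed cyclisation of 2'-hydroxychalcones to flavanones, run here as a relay in one flask. Ring C is closed by a 6-endo-trig conjugate addition of the phenol oxygen. The new stereocentre C2 is under catalyst control, the enone face being chosen in the chiral thiourea–quinuclidine pocket, because the two side-chain stereocentres are too remote to bias it. The step needs linear regioselectivity, secured by the bulky chelated dppf–rhodium fragment and by the ortho-substituted aryl group on the internal alkyne carbon; chemoselectivity for the alkyne over the trisubstituted alkene, which is inert to hydroacylation; and closure through a single oxygen, secured because O1 is the only free phenol. Base-free generation of the rhodium aryloxide keeps the chalcone, whose hydrogen-bonded phenol does not add thermally, from closing before the chiral catalyst is present.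

Step 11
Reactants: 19 (2S)-2-[2,4-bis(methoxymethoxy)phenyl]-8-[(2R)-2-[(2S)-1-[tert-butyl(dimethyl)silyl]oxypropan-2-yl]-5-methylhex-4-en-1-yl]-5,7-bis(methoxymethoxy)-2,3-dihydro-4H-chromen-4-one
Product: 20 (2S)-2-(2,4-dihydroxyphenyl)-5,7-dihydroxy-8-[(2R)-2-[(2S)-1-hydroxypropan-2-yl]-5-methylhex-4-en-1-yl]-2,3-dihydro-4H-chromen-4-one (CNP0262638.1)
Conditions: 3 M aq. HCl, MeOH, 40 °C
Reagents that add atoms: none
Why: Acid-catalysed acetal exchange and silyl ether methanolysis should free all five hydroxyl groups, the alkene having no phenol placed for six-membered ring closure and the flavanone not ring-opening under acid, so that C2 should hold.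

Compound list
1 | (S)-4-methyldihydrofuran-2(3H)-one [(S)-β-methyl-γ-butyrolactone] | O=C1C[C@H](C)CO1 | starting material
2 | 1-bromo-3-methylbut-2-ene (prenyl bromide) | CC(C)=CCBr | starting material
3 | lithium enolate of 1 [lithium (4S)-4-methyl-4,5-dihydrofuran-2-olate] | [Li]OC1=C[C@H](C)CO1 | intermediate (not isolated)
4 | (3S,4S)-4-methyl-3-(3-methylbut-2-en-1-yl)dihydrofuran-2(3H)-one (trans) | CC(C)=CC[C@H](C(=O)O1)[C@H](C)C1 | intermediate
5 | phloroglucinol (benzene-1,3,5-triol) | Oc1cc(O)cc(O)c1 | starting material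
6 | 1,3,5-tris(methoxymethoxy)benzene | COCOc1cc(OCOC)cc(OCOC)c1 | intermediate
7 | [2,4,6-tris(methoxymethoxy)phenyl]lithium | [Li]c1c(OCOC)cc(OCOC)cc1OCOC | intermediate (not isolated)
8 | (2S,3S)-4-hydroxy-3-methyl-2-(3-methylbut-2-en-1-yl)-1-[2,4,6-tris(methoxymethoxy)phenyl]butan-1-one | CC(C)=CC[C@H](C(=O)c1c(OCOC)cc(OCOC)cc1OCOC)[C@H](C)CO | intermediate
9 | (2S,3S)-4-[tert-butyl(dimethyl)silyl]oxy-3-methyl-2-(3-methylbut-2-en-1-yl)-1-[2,4,6-tris(methoxymethoxy)phenyl]butan-1-one | CC(C)=CC[C@H](C(=O)c1c(OCOC)cc(OCOC)cc1OCOC)[C@H](C)CO[Si](C)(C)C(C)(C)C | intermediate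
10 | (2S,3S)-4-[tert-butyl(dimethyl)silyl]oxy-1-[2-hydroxy-4,6-bis(methoxymethoxy)phenyl]-3-methyl-2-(3-methylbut-2-en-1-yl)butan-1-one | CC(C)=CC[C@H](C(=O)c1c(O)cc(OCOC)cc1OCOC)[C@H](C)CO[Si](C)(C)C(C)(C)C | intermediate
11 | ethyl aryl carbonate of 10 (phenol oxygen carrying CO2Et, ketone intact) | CC(C)=CC[C@H](C(=O)c1c(OC(=O)OCC)cc(OCOC)cc1OCOC)[C@H](C)CO[Si](C)(C)C(C)(C)C | intermediate (not isolated)
12 | ortho-quinone methide: 6-alkylidene-3,5-bis(methoxymethoxy)cyclohexa-2,4-dien-1-one carrying the silylated side chain on the exocyclic carbon | CC(C)=CC[C@H](C=C1C(=O)C=C(OCOC)C=C1OCOC)[C@H](C)CO[Si](C)(C)C(C)(C)C | intermediate (not isolated)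
13 | 2-[(2R)-2-[(2S)-1-[tert-butyl(dimethyl)silyl]oxypropan-2-yl]-5-methylhex-4-en-1-yl]-3,5-bis(methoxymethoxy)phenol | CC(C)=CC[C@H](Cc1c(O)cc(OCOC)cc1OCOC)[C@H](C)CO[Si](C)(C)C(C)(C)C | intermediate
14 | 3-[(2R)-2-[(2S)-1-[tert-butyl(dimethyl)silyl]oxypropan-2-yl]-5-methylhex-4-en-1-yl]-2-hydroxy-4,6-bis(methoxymethoxy)benzaldehyde | CC(C)=CC[C@H](Cc1c(O)c(C=O)c(OCOC)cc1OCOC)[C@H](C)CO[Si](C)(C)C(C)(C)C | intermediate
15 | 2,4-dihydroxybenzaldehyde | O=Cc1ccc(O)cc1O | starting material
16 | 2,4-bis(methoxymethoxy)benzaldehyde | COCOc1ccc(C=O)c(OCOC)c1 | intermediate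
17 | 1-ethynyl-2,4-bis(methoxymethoxy)benzene | C#Cc1ccc(OCOC)cc1OCOC | intermediate
18 | (E)-3-[2,4-bis(methoxymethoxy)phenyl]-1-[3-[(2R)-2-[(2S)-1-[tert-butyl(dimethyl)silyl]oxypropan-2-yl]-5-methylhex-4-en-1-yl]-2-hydroxy-4,6-bis(methoxymethoxy)phenyl]prop-2-en-1-one | CC(C)=CC[C@H](Cc1c(O)c(C(=O)/C=C/c2ccc(OCOC)cc2OCOC)c(OCOC)cc1OCOC)[C@H](C)CO[Si](C)(C)C(C)(C)C | intermediate (not isolated)
19 | (2S)-2-[2,4-bis(methoxymethoxy)phenyl]-8-[(2R)-2-[(2S)-1-[tert-butyl(dimethyl)silyl]oxypropan-2-yl]-5-methylhex-4-en-1-yl]-5,7-bis(methoxymethoxy)-2,3-dihydro-4H-chromen-4-one | CC(C)=CC[C@H](Cc1c(OCOC)cc(OCOC)c2c1O[C@H](c1ccc(OCOC)cc1OCOC)CC2=O)[C@H](C)CO[Si](C)(C)C(C)(C)C | intermediate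
20 | (2S)-2-(2,4-dihydroxyphenyl)-5,7-dihydroxy-8-[(2R)-2-[(2S)-1-hydroxypropan-2-yl]-5-methylhex-4-en-1-yl]-2,3-dihydro-4H-chromen-4-one | CC(C)=CC[C@H](Cc1c(O)cc(O)c2c1O[C@H](c1ccc(O)cc1O)CC2=O)[C@H](C)CO | target

Total step count: 11. Longest linear sequence: 8 steps (steps 1, 3, 4, 5, 6, 7, 10, 11).

Steps most likely to fail

Step 10. Facial selectivity in the oxa-Michael closure of the non-activated, electron-rich enone may be poor, or the acyl group may be delivered to the internal alkyne carbon. The fallback sets out from 14 and comes back at 19, building the C2–C3 bond by condensation and closing an activated acceptor instead. Aldol addition of the lithium enolate of allyl acetate (excess, LDA, THF, −78 °C) to 14 should give the allyl β-hydroxy ester F1. Benzylic oxidation with MnO2 should give the allyl β-keto ester F2. Knoevenagel condensation with aldehyde 16 (piperidine, AcOH, toluene) should give the alkylidene β-keto ester F3. The appropriate pseudoenantiomer of the same thiourea should close this doubly activated acceptor at low temperature to the allyl (2S)-flavanone-3-carboxylate F4. Deallylation–decarboxylation with Pd(PPh3)4 and morpholine in THF under neutral conditions should then return 19.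

Step 3. The hindered aryllithium may act as a base on the α-branched lactone, causing enolisation with loss of configuration at the α-carbon or simple return of lactone. The fallback sets out from 4 and comes back at 8, replacing acyl substitution by addition to an aldehyde followed by oxidation. Reduction with DIBAL (toluene, −78 °C) should give the lactol F5. Addition of excess aryllithium 7 to its open hydroxy-aldehyde form should give the benzylic diol F6. Selective benzylic oxidation with MnO2 in CH2Cl2 should return 8.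

Step 5. The Lewis acid may over-cleave a second acetal or remove the silyl ether. The fallback sets out from 8 and comes back at 10, changing the order of events so that no silyl ether is present when the acetal is cleaved, and using hydrogen-bond-assisted protic acetal exchange instead of chelation. Catalytic HCl in MeOH at 0 °C should cleave the carbonyl-flanked ether of 8 to give the phenol–alcohol F7. Chemoselective silylation of the primary alcohol in the presence of the hydrogen-bonded phenol (TBSCl, Et3N, DMAP, CH2Cl2, 0 °C) should return 10.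

Further compounds
F1 | step 10 | allyl 3-hydroxy-3-[3-[(2R)-2-[(2S)-1-[tert-butyl(dimethyl)silyl]oxypropan-2-yl]-5-methylhex-4-en-1-yl]-2-hydroxy-4,6-bis(methoxymethoxy)phenyl]propanoate (carbinol epimers) | CC(C)=CC[C@H](Cc1c(O)c(C(O)CC(=O)OCC=C)c(OCOC)cc1OCOC)[C@H](C)CO[Si](C)(C)C(C)(C)C
F2 | step 10 | allyl 3-oxo-3-[3-[(2R)-2-[(2S)-1-[tert-butyl(dimethyl)silyl]oxypropan-2-yl]-5-methylhex-4-en-1-yl]-2-hydroxy-4,6-bis(methoxymethoxy)phenyl]propanoate | CC(C)=CC[C@H](Cc1c(O)c(C(=O)CC(=O)OCC=C)c(OCOC)cc1OCOC)[C@H](C)CO[Si](C)(C)C(C)(C)C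
F3 | step 10 | allyl 2-[2,4-bis(methoxymethoxy)benzylidene]-3-oxo-3-aryl-propanoate (aryl as in F2; alkene isomers) | CC(C)=CC[C@H](Cc1c(O)c(C(=O)C(=Cc2ccc(OCOC)cc2OCOC)C(=O)OCC=C)c(OCOC)cc1OCOC)[C@H](C)CO[Si](C)(C)C(C)(C)C
F4 | step 10 | allyl (2S)-2-[2,4-bis(methoxymethoxy)phenyl]-8-[(2R)-2-[(2S)-1-[tert-butyl(dimethyl)silyl]oxypropan-2-yl]-5-methylhex-4-en-1-yl]-5,7-bis(methoxymethoxy)-4-oxochromane-3-carboxylate | CC(C)=CC[C@H](Cc1c(OCOC)cc(OCOC)c2c1O[C@H](c1ccc(OCOC)cc1OCOC)C(C(=O)OCC=C)C2=O)[C@H](C)CO[Si](C)(C)C(C)(C)C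
F5 | step 3 | (3S,4S)-4-methyl-3-(3-methylbut-2-en-1-yl)tetrahydrofuran-2-ol (lactol, anomers) | CC(C)=CC[C@H](C(O)O1)[C@H](C)C1
F6 | step 3 | (2S,3S)-2-methyl-3-(3-methylbut-2-en-1-yl)-4-[2,4,6-tris(methoxymethoxy)phenyl]butane-1,4-diol (carbinol epimers) | CC(C)=CC[C@H](C(O)c1c(OCOC)cc(OCOC)cc1OCOC)[C@H](C)CO
F7 | step 5 | (2S,3S)-4-hydroxy-1-[2-hydroxy-4,6-bis(methoxymethoxy)phenyl]-3-methyl-2-(3-methylbut-2-en-1-yl)butan-1-one | CC(C)=CC[C@H](C(=O)c1c(O)cc(OCOC)cc1OCOC)[C@H](C)CO
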